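Slowness sets in early in the dusk run: the substrate reaches 27.5% of its charge by 10.0 s, and from there to 60.0 s it falls about 31.0 times more slowly than in those first seconds. The readings therefore show two time scales, a quick fall and a slow one.

| flask | substrate | remark | time |
|---|---|---|---|
| dusk | 8.7 × 10⁻⁴ M | run made earlier |  |
| summer | 0.015 M | run made earlier |  |
| north-west | 6.0 × 10⁻⁴ M |  | 2.0 min |
| north-east | 0.0012 M |  | 2.0 min |
| south-east | 0.0025 M |  | 2.0 min |
| west | 0.0050 M |  | 2.0 min |
| north | 0.010 M |  | 2.0 min |

| run | time / s | target / % | substrate / % |
|---|---|---|---|
| dusk | 10.0 | 2.1 | 27.5 |
| dusk | 20.0 | 5.1 | 22.5 |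
| dusk | 40.0 | 11.6 | 18.9 |
| dusk | 60.0 | 20.8 | 15.8 |
| summer | 10.0 | 2.2 | 28.1 |
| summer | 12.0 | 2.7 | 26.6 |
| summer | 25.0 | 7.0 | 21.5 |
| summer | 60.0 | 21.1 | 16.6 |

(each reading ± 0.5 percentage points)

* amount of target at the end, in percent of the substrate charged for north-west, north-east, south-east, west, north, in this order
* how the row runs (falls, then rises / rises, then falls / hardly changes / rises all the way / falls all the way)

The last rows of the two runs carry the argument. At 60.0 s the dusk run shows substrate and target, yet 63.4% of the charge appears in neither column, so the substrate has gone into something unseen. If the quick fall is taken as a fast pre-equilibrium, the useful reading is what it leaves free. The dusk run holds 0.199 at 60.0 s as its free share, [substrate] divided by all that is not yet target. The summer run, with 17.2 times the charge, holds 0.210 at 60.0 s. Its target reads 21.1% against 20.8% in the dusk run, a gap of 0.3 percentage points where a reading scatters by 0.5 points.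

So in these two runs the free share and the target percentage show no trend with the charge beyond the scatter of the readings, and the reckoning made here expects a flat row. The north charge lies below the summer charge, and the north-east charge above the dusk charge, but north-west stands 1.45 times below the dusk charge. This reckoning gives the flatness and no level.

The forecast gives the level, 44% at each point, and says the row hardly changes, on the ground that “their percentage profiles agree within the scatter”.

North-west ends at 45.2% target and north at 45.2%, so the row hardly changes.

    substrate ⇌ intermediate A (K = 2.30, k = 0.190 s⁻¹)
    substrate → intermediate B (k = 0.0280 s⁻¹)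
    substrate ⇌ intermediate C (K = 0.440, k = 0.00180 s⁻¹)
    intermediate B → target (k = 0.0210 s⁻¹)

The local order of the target at the end in south-east, its percent change per percent of substrate concentration, is 0. Carried to north at 1.00 min, where target stands at 20.7%, the dusk free share gives a [substrate] of 15.8%, and north holds 15.8%. In north-west at 2.00 min the same share gives 10.9%, but north-west holds 9.73%, a free share of 0.178.

Readings and results come from a simulation for an exercise.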